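**Plan**

Numbering: C1 (alkyne CH) to C15 (CH3). Ring A = O–C7–C8–C9–C10 (enol ether ring), ring B = O–C9–C10–C11–C12.
Enabling feature: in ring B, C10 carries an oxygen and C11 is a CH2 next to C12–O. A 3-oxygenated oxolane of this kind is the Baeyer–Villiger image of a 3-acetyl oxolane, which is the product of a Prins cyclization–pinacol shift of an allylic diol acetal.
Retrosynthetic cuts, in order: C8–Br and C13–Br (from alcohols, inversion); O–C7 (alkyne hydroalkoxylation); C5–C6 (copper coupling); C6≡C7 (homologation of a ring A lactone); C10–O (Baeyer–Villiger); then C11–C12 and C9–C10 together.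
Forward order: ring B first (key step), then a temporary cis-fused γ-lactone standing in for ring A, then the chain is joined at the alkyne, and ring A (enol ether) closes last.
Stereochemistry: C8 from methyl (S)-glycerate acetonide; C9 by chelation-controlled reduction, carried through the key step with retention; C10 by the chair Prins–pinacol event; C12 by base equilibration on the bicyclic lactone; C13 by Felkin–Anh reduction then inversion; C8–Br by inversion; E enol ether by syn insertion; Z alkene from (Z)-pent-2-en-4-yn-1-ol.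

Key step: step 6

Assumption: compounds 1, 7 and 21 are taken as purchasable; the configuration drawn at the tertiary carbinol of 6 is the one expected from chelation control and is irrelevant, because that carbon becomes the acetyl carbonyl in step 6.

**Route**

Step 1
Reactants: 1 methyl (4S)-2,2-dimethyl-1,3-dioxolane-4-carboxylate
Product: 2 (4S)-N-methoxy-N,2,2-trimethyl-1,3-dioxolane-4-carboxamide
Conditions: MeNH(OMe)·HCl, i-PrMgCl, THF, −20 °C
Reagents that add atoms: N,O-dimethylhydroxylamine hydrochloride, CNOC.Cl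
Why: Weinreb amide formation by magnesium amide aminolysis of the ester at low temperature, which should leave the α-stereocenter (C8) untouched.

Step 2
Reactants: 2 (4S)-N-methoxy-N,2,2-trimethyl-1,3-dioxolane-4-carboxamide
Product: 3 1-[(4S)-2,2-dimethyl-1,3-dioxolan-4-yl]-2-methylprop-2-en-1-one
Conditions: CH2=C(CH3)MgBr, THF, 0 °C
Reagents that add atoms: isopropenylmagnesium bromide, CC(=C)[Mg]Br
Why: Grignard acylation of the Weinreb amide should stop at the ketone through the stable chelated tetrahedral intermediate.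

Step 3
Reactants: 3 1-[(4S)-2,2-dimethyl-1,3-dioxolan-4-yl]-2-methylprop-2-en-1-one
Product: 4 (1R)-1-[(4S)-2,2-dimethyl-1,3-dioxolan-4-yl]-2-methylprop-2-en-1-ol
Conditions: Zn(BH4)2, Et2O, −30 °C
Reagents that add atoms: none
Why: Chelation-controlled 1,2-reduction, in which zinc bridges the carbonyl and the α-oxygen of the dioxolane and hydride adds from the face opposite the ring CH2, should set C9 anti (erythro) to the C8 oxygen.

Step 4
Reactants: 4 (1R)-1-[(4S)-2,2-dimethyl-1,3-dioxolan-4-yl]-2-methylprop-2-en-1-ol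
Product: 5 (1S)-1-[(4S)-2,2-dimethyl-1,3-dioxolan-4-yl]-1-hydroxypropan-2-one
Conditions: O3, CH2Cl2/MeOH, −78 °C; then Me2S
Reagents that add atoms: ozone, [O-][O+]=O
Why: Ozonolysis of the 1,1-disubstituted alkene with reductive work-up unmasks the methyl ketone without touching the stereocenters.

Step 5
Reactants: 5 (1S)-1-[(4S)-2,2-dimethyl-1,3-dioxolan-4-yl]-1-hydroxypropan-2-one
Product: 6 (1S,2S)-1-[(4S)-2,2-dimethyl-1,3-dioxolan-4-yl]-2-methylbut-3-ene-1,2-diol
Conditions: CH2=CHMgBr (3 equiv), THF, −78 → 0 °C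
Reagents that add atoms: vinylmagnesium bromide, C=C[Mg]Br
Why: Grignard 1,2-addition to the ketone, with magnesium chelated between the C9 alkoxide and the carbonyl, should deliver vinyl to one face; the new tertiary center is of no consequence because it is lost in step 6.

Step 6
Reactants: 6 (1S,2S)-1-[(4S)-2,2-dimethyl-1,3-dioxolan-4-yl]-2-methylbut-3-ene-1,2-diol; 7 2-ethylacrolein (2-methylidenebutanal)
Product: 9 1-[(2R,3S,5S)-5-(but-1-en-2-yl)-2-[(4S)-2,2-dimethyl-1,3-dioxolan-4-yl]oxolan-3-yl]ethan-1-one, via dioxolane acetal 8 (not isolated)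
Conditions: TsOH (cat.), MgSO4, CH2Cl2, rt; then SnCl4 (2.2 equiv), −78 → −20 °C
Reagents that add atoms: none
Why: SnCl4 opens acetal 8 at the tertiary allylic oxygen to the (E)-oxocarbenium ion on the C9 oxygen, the vinyl terminus C11 adds to C12 through a chair to give an oxanyl cation at C10, and a 1,2-shift of C9 from the stannyloxy carbon to C10 (pinacol step) forms the acetyl C=O and contracts the ring, so that C11–C12 and C9–C10 are made in one operation. The closest known reaction type is the Prins cyclization–pinacol rearrangement of allylic diol acetals to 3-acyl tetrahydrofurans. Ring B closes first as a six-membered ring by 6-endo-trig attack of the alkene on the oxocarbenium ion and becomes the five-membered oxolane by the ring-contracting alkyl shift. C9 keeps the configuration of diol 6 because the migrating carbon moves with retention, C12 is set by the E-oxocarbenium ion with its butenyl group equatorial in the chair (cis to the C9 side chain), and C10 by the suprafacial shift, which places acetyl cis to the C9 side chain (all-cis ring). The step needs ionization toward the oxocarbenium ion on the C9 oxygen and shift of the ring bond in preference to methyl shift or elimination: the other ionization mode cannot cyclize and is reversible, and the bond to C9 is the one aligned with the empty orbital at C10. The cis configuration at C12 is the wrong one for the target and is corrected in step 11.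

Step 7
Reactants: 9 1-[(2R,3S,5S)-5-(but-1-en-2-yl)-2-[(4S)-2,2-dimethyl-1,3-dioxolan-4-yl]oxolan-3-yl]ethan-1-one
Product: 10 (2R,3S,5S)-5-(but-1-en-2-yl)-2-[(4S)-2,2-dimethyl-1,3-dioxolan-4-yl]oxolan-3-yl acetate
Conditions: (Me3SiO)2, Me3SiOTf (cat.), CH2Cl2, −40 → 0 °C
Reagents that add atoms: bis(trimethylsilyl) peroxide, C[Si](C)(C)OO[Si](C)(C)C
Why: Baeyer–Villiger oxidation with a silyl peroxide, a reagent that does not epoxidize alkenes, should let the secondary C10 migrate in preference to methyl with retention, which places the C10 oxygen cis to the C9 side chain.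

Step 8
Reactants: 10 (2R,3S,5S)-5-(but-1-en-2-yl)-2-[(4S)-2,2-dimethyl-1,3-dioxolan-4-yl]oxolan-3-yl acetate
Product: 11 (1S)-1-[(2R,3S,5S)-5-(but-1-en-2-yl)-3-hydroxyoxolan-2-yl]ethane-1,2-diol
Conditions: HCl (cat.), MeOH, 0 °C → rt
Reagents that add atoms: none
Why: Acid-catalysed transacetalization and transesterification in methanol should remove the isopropylidene group and the acetate in one operation.

Step 9
Reactants: 11 (1S)-1-[(2R,3S,5S)-5-(but-1-en-2-yl)-3-hydroxyoxolan-2-yl]ethane-1,2-diol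
Product: 13 (3R,3aS,5S,6aS)-5-(but-1-en-2-yl)-3-hydroxyhexahydrofuro[3,2-b]furan-2(3H)-one, via bicyclic lactol 12 (not isolated)
Conditions: TEMPO (0.2 equiv), PhI(OAc)2 (2.5 equiv), CH2Cl2, rt
Reagents that add atoms: none
Why: Nitroxyl-catalysed oxidative lactonization takes the primary alcohol to the aldehyde, which the cis C10 hydroxyl traps as lactol 12 and which is oxidized on to the cis-fused γ-lactone (the temporary stand-in for ring A), while the secondary alcohols react much more slowly.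

Step 10
Reactants: 13 (3R,3aS,5S,6aS)-5-(but-1-en-2-yl)-3-hydroxyhexahydrofuro[3,2-b]furan-2(3H)-one
Product: 14 (3R,3aR,5S,6aS)-5-(but-1-en-2-yl)-3-[(tert-butyldimethylsilyl)oxy]hexahydrofuro[3,2-b]furan-2(3H)-one
Conditions: t-BuMe2SiOTf, 2,6-lutidine, CH2Cl2, −78 → 0 °C
Reagents that add atoms: tert-butyldimethylsilyl triflate, CC(C)(C)[Si](C)(C)OS(=O)(=O)C(F)(F)F
Why: Silyl ether formation with the reactive silyl triflate should protect the hindered α-hydroxyl of the lactone.

Step 11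
Reactants: 14 (3R,3aR,5S,6aS)-5-(but-1-en-2-yl)-3-[(tert-butyldimethylsilyl)oxy]hexahydrofuro[3,2-b]furan-2(3H)-one
Product: 16 (3R,3aR,5R,6aS)-3-[(tert-butyldimethylsilyl)oxy]-5-propanoylhexahydrofuro[3,2-b]furan-2(3H)-one, via endo ketone 15 (not isolated)
Conditions: O3, CH2Cl2, −78 °C; Me2S; then DBU (0.3 equiv), rt
Reagents that add atoms: ozone, [O-][O+]=O
Why: Ozonolysis gives the ethyl ketone, and DBU should then equilibrate the α-alkoxy ketone center C12 through its enol from the concave (endo) to the convex (exo) face of the cis-fused bicycle, away from the endo silyloxy group, while the less acidic lactone α-position C8 should not exchange.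

Step 12
Reactants: 16 (3R,3aR,5R,6aS)-3-[(tert-butyldimethylsilyl)oxy]-5-propanoylhexahydrofuro[3,2-b]furan-2(3H)-one
Product: 17 (3R,3aR,5R,6aS)-3-[(tert-butyldimethylsilyl)oxy]-5-[(1R)-1-hydroxypropyl]hexahydrofuro[3,2-b]furan-2(3H)-one
Conditions: LiBH(s-Bu)3, THF, −78 °C
Reagents that add atoms: none
Why: Felkin–Anh reduction with a bulky borohydride, with the ring C–O bond anti to the incoming hydride and the attack passing the C12 hydrogen, should give the threo (13R) alcohol, and the lactone is inert at this temperature.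

Step 13
Reactants: 17 (3R,3aR,5R,6aS)-3-[(tert-butyldimethylsilyl)oxy]-5-[(1R)-1-hydroxypropyl]hexahydrofuro[3,2-b]furan-2(3H)-one
Product: 18 (3R,3aR,5R,6aS)-5-[(1S)-1-bromopropyl]-3-[(tert-butyldimethylsilyl)oxy]hexahydrofuro[3,2-b]furan-2(3H)-one
Conditions: CBr4, PPh3, pyridine, toluene, 60 °C
Reagents that add atoms: carbon tetrabromide, BrC(Br)(Br)Br
Why: Appel reaction, in which bromide displaces the alkoxyphosphonium ion by SN2 with inversion, should give the (13S) bromide on a robust intermediate.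

Step 14
Reactants: 18 (3R,3aR,5R,6aS)-5-[(1S)-1-bromopropyl]-3-[(tert-butyldimethylsilyl)oxy]hexahydrofuro[3,2-b]furan-2(3H)-one
Product: 20 (2R,3S,5R)-5-[(1S)-1-bromopropyl]-2-[(1S)-1-[(tert-butyldimethylsilyl)oxy]prop-2-yn-1-yl]oxolan-3-ol, via bromo lactol 19 (not isolated)
Conditions: i-Bu2AlH, CH2Cl2, −78 °C; MeOH; then K2CO3, dimethyl (1-diazo-2-oxopropyl)phosphonate, MeOH, 0 °C → rt
Reagents that add atoms: dimethyl (1-diazo-2-oxopropyl)phosphonate, CC(=O)C(=[N+]=[N-])P(=O)(OC)OC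
Why: Partial reduction of the lactone gives lactol 19, whose open hydroxy aldehyde form should undergo Seyferth–Gilbert homologation with the Ohira–Bestmann reagent to the terminal alkyne (C7≡C6) and free the C10 hydroxyl.

Step 15
Reactants: 21 (2Z)-pent-2-en-4-yn-1-ol
Product: 23 (2Z)-5-(trimethylsilyl)pent-2-en-4-yn-1-ol, via bis-silyl compound 22 (not isolated)
Conditions: n-BuLi (2.1 equiv), THF, −78 °C; Me3SiCl (2.2 equiv); then 1 M HCl
Reagents that add atoms: chlorotrimethylsilane, C[Si](C)(C)Cl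
Why: Double deprotonation and silylation followed by selective hydrolysis of the labile O–Si bond should leave the C-silyl alkyne, the Z alkene coming from the starting material.

Step 16
Reactants: 23 (2Z)-5-(trimethylsilyl)pent-2-en-4-yn-1-ol
Product: 24 [(3Z)-5-bromopent-3-en-1-yn-1-yl]trimethylsilane
Conditions: CBr4, PPh3, CH2Cl2, 0 °C
Reagents that add atoms: carbon tetrabromide, BrC(Br)(Br)Br
Why: Appel reaction at the primary allylic alcohol proceeds by SN2 and should not touch the Z alkene.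

Step 17
Reactants: 20 (2R,3S,5R)-5-[(1S)-1-bromopropyl]-2-[(1S)-1-[(tert-butyldimethylsilyl)oxy]prop-2-yn-1-yl]oxolan-3-ol; 24 [(3Z)-5-bromopent-3-en-1-yn-1-yl]trimethylsilane
Product: 25 (2R,3S,5R)-5-[(1S)-1-bromopropyl]-2-[(1S,5Z)-1-[(tert-butyldimethylsilyl)oxy]-8-(trimethylsilyl)oct-5-ene-2,7-diyn-1-yl]oxolan-3-ol
Conditions: CuI (20 mol %), K2CO3, Bu4NCl (cat.), DMF, rt
Reagents that add atoms: none
Why: Copper-catalysed coupling of the terminal alkyne (as its copper acetylide) with the primary allylic bromide in the SN2 sense should form C5–C6 and keep the Z alkene.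

Step 18
Reactants: 25 (2R,3S,5R)-5-[(1S)-1-bromopropyl]-2-[(1S,5Z)-1-[(tert-butyldimethylsilyl)oxy]-8-(trimethylsilyl)oct-5-ene-2,7-diyn-1-yl]oxolan-3-ol
Product: 26 (2E,3R,3aR,5R,6aS)-5-[(1S)-1-bromopropyl]-3-[(tert-butyldimethylsilyl)oxy]-2-[(3Z)-6-(trimethylsilyl)hex-3-en-5-yn-1-ylidene]hexahydrofuro[3,2-b]furan
Conditions: La[N(SiMe3)2]3 (10 mol %), C6H6, 60 °C
Reagents that add atoms: none
Why: Lanthanide-catalysed intramolecular hydroalkoxylation, in which the C10 lanthanum alkoxide adds to the alkyne by syn insertion in a 5-exo-dig closure of ring A and protonolysis of the vinyl–lanthanum bond occurs with retention, should put H cis and C5 trans to the ring oxygen, which is the E enol ether.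

Step 19
Reactants: 26 (2E,3R,3aR,5R,6aS)-5-[(1S)-1-bromopropyl]-3-[(tert-butyldimethylsilyl)oxy]-2-[(3Z)-6-(trimethylsilyl)hex-3-en-5-yn-1-ylidene]hexahydrofuro[3,2-b]furan
Product: 27 (2E,3R,3aS,5R,6aS)-5-[(1S)-1-bromopropyl]-2-[(3Z)-hex-3-en-5-yn-1-ylidene]hexahydrofuro[3,2-b]furan-3-ol
Conditions: Bu4NF, AcOH, THF, 0 °C
Reagents that add atoms: none
Why: Fluoride-mediated desilylation cleaves the O–Si and the alkynyl C–Si bonds, and acetic acid buffers the basicity so that the secondary bromide, the enol ether and the skipped enyne should survive.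

Step 20
Reactants: 27 (2E,3R,3aS,5R,6aS)-5-[(1S)-1-bromopropyl]-2-[(3Z)-hex-3-en-5-yn-1-ylidene]hexahydrofuro[3,2-b]furan-3-ol
Product: 28 (2E,3S,3aR,5R,6aS)-3-bromo-5-[(1S)-1-bromopropyl]-2-[(3Z)-hex-3-en-5-yn-1-ylidene]hexahydrofuro[3,2-b]furan
Conditions: CBr4, PPh3, 2,6-lutidine, CH2Cl2, 0 °C
Reagents that add atoms: carbon tetrabromide, BrC(Br)(Br)Br
Why: Appel reaction, in which bromide attacks the alkoxyphosphonium ion at C8 from the open convex face with inversion, should turn the endo alcohol into the exo bromide of the target.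

**Compound list**

1 | methyl (4S)-2,2-dimethyl-1,3-dioxolane-4-carboxylate | COC(=O)[C@@H]1COC(C)(C)O1 | starting material
2 | (4S)-N-methoxy-N,2,2-trimethyl-1,3-dioxolane-4-carboxamide | CON(C)C(=O)[C@@H]1COC(C)(C)O1 | intermediate
3 | 1-[(4S)-2,2-dimethyl-1,3-dioxolan-4-yl]-2-methylprop-2-en-1-one | CC(=C)C(=O)[C@@H]1COC(C)(C)O1 | intermediate
4 | (1R)-1-[(4S)-2,2-dimethyl-1,3-dioxolan-4-yl]-2-methylprop-2-en-1-ol (anti) | CC(=C)[C@@H](O)[C@@H]1COC(C)(C)O1 | intermediate
5 | (1S)-1-[(4S)-2,2-dimethyl-1,3-dioxolan-4-yl]-1-hydroxypropan-2-one | CC(=O)[C@@H](O)[C@@H]1COC(C)(C)O1 | intermediate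
6 | (1S,2S)-1-[(4S)-2,2-dimethyl-1,3-dioxolan-4-yl]-2-methylbut-3-ene-1,2-diol | C=C[C@](C)(O)[C@@H](O)[C@@H]1COC(C)(C)O1 | intermediate
7 | 2-ethylacrolein (2-methylidenebutanal) | CCC(=C)C=O | starting material
8 | (4S,5S)-2-(but-1-en-2-yl)-4-[(4S)-2,2-dimethyl-1,3-dioxolan-4-yl]-5-ethenyl-5-methyl-1,3-dioxolane, both epimers at the acetal carbon (not isolated) | CCC(=C)C1O[C@@H]([C@@H]2COC(C)(C)O2)[C@](C)(C=C)O1 | intermediate
9 | 1-[(2R,3S,5S)-5-(but-1-en-2-yl)-2-[(4S)-2,2-dimethyl-1,3-dioxolan-4-yl]oxolan-3-yl]ethan-1-one (all-cis oxolane) | CC(=O)[C@H]1C[C@@H](C(=C)CC)O[C@H]1[C@@H]2COC(C)(C)O2 | intermediate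
10 | (2R,3S,5S)-5-(but-1-en-2-yl)-2-[(4S)-2,2-dimethyl-1,3-dioxolan-4-yl]oxolan-3-yl acetate | CC(=O)O[C@H]1C[C@@H](C(=C)CC)O[C@H]1[C@@H]2COC(C)(C)O2 | intermediate
11 | (1S)-1-[(2R,3S,5S)-5-(but-1-en-2-yl)-3-hydroxyoxolan-2-yl]ethane-1,2-diol | C=C(CC)[C@@H]1C[C@H](O)[C@@H](O1)[C@@H](O)CO | intermediate
12 | (3R,3aS,5S,6aS)-5-(but-1-en-2-yl)hexahydrofuro[3,2-b]furan-2,3-diol, both anomers (not isolated) | C=C(CC)[C@@H]1C[C@@H]2OC(O)[C@H](O)[C@@H]2O1 | intermediate
13 | (3R,3aS,5S,6aS)-5-(but-1-en-2-yl)-3-hydroxyhexahydrofuro[3,2-b]furan-2(3H)-one (OH and butenyl both endo) | C=C(CC)[C@@H]1C[C@@H]2OC(=O)[C@H](O)[C@@H]2O1 | intermediate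
14 | (3R,3aR,5S,6aS)-5-(but-1-en-2-yl)-3-[(tert-butyldimethylsilyl)oxy]hexahydrofuro[3,2-b]furan-2(3H)-one | C=C(CC)[C@@H]1C[C@@H]2OC(=O)[C@H](O[Si](C)(C)C(C)(C)C)[C@@H]2O1 | intermediate
15 | (3R,3aR,5S,6aS)-3-[(tert-butyldimethylsilyl)oxy]-5-propanoylhexahydrofuro[3,2-b]furan-2(3H)-one, endo ketone (not isolated) | CCC(=O)[C@@H]1C[C@@H]2OC(=O)[C@H](O[Si](C)(C)C(C)(C)C)[C@@H]2O1 | intermediate
16 | (3R,3aR,5R,6aS)-3-[(tert-butyldimethylsilyl)oxy]-5-propanoylhexahydrofuro[3,2-b]furan-2(3H)-one, exo ketone | CCC(=O)[C@H]1C[C@@H]2OC(=O)[C@H](O[Si](C)(C)C(C)(C)C)[C@@H]2O1 | intermediate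
17 | (3R,3aR,5R,6aS)-3-[(tert-butyldimethylsilyl)oxy]-5-[(1R)-1-hydroxypropyl]hexahydrofuro[3,2-b]furan-2(3H)-one | CC[C@@H](O)[C@H]1C[C@@H]2OC(=O)[C@H](O[Si](C)(C)C(C)(C)C)[C@@H]2O1 | intermediate
18 | (3R,3aR,5R,6aS)-5-[(1S)-1-bromopropyl]-3-[(tert-butyldimethylsilyl)oxy]hexahydrofuro[3,2-b]furan-2(3H)-one | CC[C@H](Br)[C@H]1C[C@@H]2OC(=O)[C@H](O[Si](C)(C)C(C)(C)C)[C@@H]2O1 | intermediate
19 | (3R,3aR,5R,6aS)-5-[(1S)-1-bromopropyl]-3-[(tert-butyldimethylsilyl)oxy]hexahydrofuro[3,2-b]furan-2-ol, both anomers (not isolated) | CC[C@H](Br)[C@H]1C[C@@H]2OC(O)[C@H](O[Si](C)(C)C(C)(C)C)[C@@H]2O1 | intermediate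
20 | (2R,3S,5R)-5-[(1S)-1-bromopropyl]-2-[(1S)-1-[(tert-butyldimethylsilyl)oxy]prop-2-yn-1-yl]oxolan-3-ol | CC[C@H](Br)[C@H]1C[C@H](O)[C@@H](O1)[C@@H](O[Si](C)(C)C(C)(C)C)C#C | intermediate
21 | (2Z)-pent-2-en-4-yn-1-ol | OC/C=C\C#C | starting material
22 | trimethyl{[(2Z)-5-(trimethylsilyl)pent-2-en-4-yn-1-yl]oxy}silane (not isolated) | C[Si](C)(C)OC/C=C\C#C[Si](C)(C)C | intermediate
23 | (2Z)-5-(trimethylsilyl)pent-2-en-4-yn-1-ol | OC/C=C\C#C[Si](C)(C)C | intermediate
24 | [(3Z)-5-bromopent-3-en-1-yn-1-yl]trimethylsilane | BrC/C=C\C#C[Si](C)(C)C | intermediate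
25 | (2R,3S,5R)-5-[(1S)-1-bromopropyl]-2-[(1S,5Z)-1-[(tert-butyldimethylsilyl)oxy]-8-(trimethylsilyl)oct-5-ene-2,7-diyn-1-yl]oxolan-3-ol | CC[C@H](Br)[C@H]1C[C@H](O)[C@@H](O1)[C@@H](O[Si](C)(C)C(C)(C)C)C#CC/C=C\C#C[Si](C)(C)C | intermediate
26 | (2E,3R,3aR,5R,6aS)-5-[(1S)-1-bromopropyl]-3-[(tert-butyldimethylsilyl)oxy]-2-[(3Z)-6-(trimethylsilyl)hex-3-en-5-yn-1-ylidene]hexahydrofuro[3,2-b]furan | C[Si](C)(C)C#C/C=C\C/C=C1/O[C@H]2C[C@H]([C@@H](Br)CC)O[C@H]2[C@H]1O[Si](C)(C)C(C)(C)C | intermediate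
27 | (2E,3R,3aS,5R,6aS)-5-[(1S)-1-bromopropyl]-2-[(3Z)-hex-3-en-5-yn-1-ylidene]hexahydrofuro[3,2-b]furan-3-ol | C#C/C=C\C/C=C1/O[C@H]2C[C@H]([C@@H](Br)CC)O[C@H]2[C@H]1O | intermediate
28 | (2E,3S,3aR,5R,6aS)-3-bromo-5-[(1S)-1-bromopropyl]-2-[(3Z)-hex-3-en-5-yn-1-ylidene]hexahydrofuro[3,2-b]furan | C#C/C=C\C/C=C1/O[C@H]2C[C@H]([C@@H](Br)CC)O[C@H]2[C@@H]1Br | target

**Count and risks**

Total step count: 20. Longest linear sequence: 18 (steps 1–14 and 17–20).

Steps most likely to fail:

1. Step 18 (lanthanide-catalysed ring A closure). The basic lanthanum alkoxide or amide may isomerize the skipped enediyne into conjugation or eliminate HBr from the secondary bromide. The catalyst may be slowed by the silyl ether and bromide, and any anti addition would erode the E geometry. The fallback sets out from alkynol 20 (before the copper coupling) and comes back at 26. Compound 20 is cyclized with PdCl2(MeCN)2 (cat.), p-benzoquinone and CO (1 atm) in MeOH at 0 °C. Anti-oxypalladation of the terminal alkyne by the C10 hydroxyl on divalent palladium, then CO insertion and methanolysis with retention, should give methyl (2E)-[(3R,3aR,5R,6aS)-5-[(1S)-1-bromopropyl]-3-[(tert-butyldimethylsilyl)oxy]hexahydrofuro[3,2-b]furan-2(3H)-ylidene]acetate F1, whose E geometry is fixed by the mechanism. Reduction with i-Bu2AlH (CH2Cl2, −78 °C) gives the allylic alcohol, (2E)-2-[...furan-2(3H)-ylidene]ethan-1-ol F2, and ClCO2Me/pyridine gives its methyl carbonate F3. Stille coupling of F3 (Pd2(dba)3, LiCl, DMF, rt) with tributyl[(1Z)-4-(trimethylsilyl)but-1-en-3-yn-1-yl]stannane F4 should join C5 to C4 at the less hindered allyl terminus with both double-bond geometries kept, giving 26. F4 is made from (Z)-1,2-bis(tributylstannyl)ethene and (iodoethynyl)trimethylsilane by mono-coupling with Pd(PPh3)4.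

2. Step 20 (bromination at C8, allylic to the enol ether). Bromide may attack C6 in the SN2′ sense with shift of the double bond into ring A. The alkoxyphosphonium ion may ionize or eliminate, and traces of HBr may isomerize or hydrolyse the enol ether. The fallback sets out from 27 and comes back at 28. The phosphonium activation is replaced by an isolated sulfonate: 27 with ClCH2SO2Cl and 2,6-lutidine (CH2Cl2, −20 °C) gives the chloromethanesulfonate, (2E,3R,3aR,5R,6aS)-5-[(1S)-1-bromopropyl]-2-[(3Z)-hex-3-en-5-yn-1-ylidene]hexahydrofuro[3,2-b]furan-3-yl chloromethanesulfonate F5. Displacement with LiBr in THF at 0 °C, an SN2 reaction with a soluble, non-acidic bromide source from the convex face, should give 28 with inversion.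

3. Step 7 (Baeyer–Villiger oxidation next to an alkene and an acetonide). The silyl peroxide may react too slowly with an acyclic methyl ketone, and the Lewis acid may open the isopropylidene acetal or ionize the allylic ether bond at C12. The fallback sets out from 9 and comes back at 10. The alkene is masked before a peracid is used: Br2 (1 equiv, CH2Cl2, −78 °C) adds to the butenyl group of 9 to give 1-[(2R,3S,5S)-5-(1,2-dibromobutan-2-yl)-2-[(4S)-2,2-dimethyl-1,3-dioxolan-4-yl]oxolan-3-yl]ethan-1-one F6 (both epimers at the tertiary bromide). Buffered mCPBA (NaHCO3, CH2Cl2, rt) then effects the Baeyer–Villiger oxidation to the acetate, (2R,3S,5S)-5-(1,2-dibromobutan-2-yl)-2-[(4S)-2,2-dimethyl-1,3-dioxolan-4-yl]oxolan-3-yl acetate F7. Zinc dust in AcOH/EtOH at 0 °C regenerates the alkene by reductive elimination and gives 10.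

**Further compounds**

F1 | step 18 | methyl (2E)-[(3R,3aR,5R,6aS)-5-[(1S)-1-bromopropyl]-3-[(tert-butyldimethylsilyl)oxy]hexahydrofuro[3,2-b]furan-2(3H)-ylidene]acetate | COC(=O)/C=C1/O[C@H]2C[C@H]([C@@H](Br)CC)O[C@H]2[C@H]1O[Si](C)(C)C(C)(C)C
F2 | step 18 | (2E)-2-[(3R,3aR,5R,6aS)-5-[(1S)-1-bromopropyl]-3-[(tert-butyldimethylsilyl)oxy]hexahydrofuro[3,2-b]furan-2(3H)-ylidene]ethan-1-ol | OC/C=C1/O[C@H]2C[C@H]([C@@H](Br)CC)O[C@H]2[C@H]1O[Si](C)(C)C(C)(C)C
F3 | step 18 | (2E)-2-[(3R,3aR,5R,6aS)-5-[(1S)-1-bromopropyl]-3-[(tert-butyldimethylsilyl)oxy]hexahydrofuro[3,2-b]furan-2(3H)-ylidene]ethyl methyl carbonate | COC(=O)OC/C=C1/O[C@H]2C[C@H]([C@@H](Br)CC)O[C@H]2[C@H]1O[Si](C)(C)C(C)(C)C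
F4 | step 18 | tributyl[(1Z)-4-(trimethylsilyl)but-1-en-3-yn-1-yl]stannane | CCCC[Sn](CCCC)(CCCC)/C=C\C#C[Si](C)(C)C
F5 | step 20 | (2E,3R,3aR,5R,6aS)-5-[(1S)-1-bromopropyl]-2-[(3Z)-hex-3-en-5-yn-1-ylidene]hexahydrofuro[3,2-b]furan-3-yl chloromethanesulfonate | C#C/C=C\C/C=C1/O[C@H]2C[C@H]([C@@H](Br)CC)O[C@H]2[C@H]1OS(=O)(=O)CCl
F6 | step 7 | 1-[(2R,3S,5S)-5-(1,2-dibromobutan-2-yl)-2-[(4S)-2,2-dimethyl-1,3-dioxolan-4-yl]oxolan-3-yl]ethan-1-one, both epimers at the tertiary bromide | CC(=O)[C@H]1C[C@@H](C(Br)(CBr)CC)O[C@H]1[C@@H]2COC(C)(C)O2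
F7 | step 7 | (2R,3S,5S)-5-(1,2-dibromobutan-2-yl)-2-[(4S)-2,2-dimethyl-1,3-dioxolan-4-yl]oxolan-3-yl acetate, both epimers at the tertiary bromide | CC(=O)O[C@H]1C[C@@H](C(Br)(CBr)CC)O[C@H]1[C@@H]2COC(C)(C)O2
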